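## Retrosynthetic overview

1. The butenolide is closed last by ring-closing metathesis (C13=C14). Before it come acetylation, reduction of a C11 ketone, and a zinc Barbier union (C11–C12) of albicanal with allyl 2-(bromomethyl)acrylate.
2. Albicanal comes from methyl albicanate, made by deconjugation of methyl drim-8-en-11-oate. That ester comes from carbonylation of the C9 enol triflate of a bicyclic C9 ketone (C11 enters as CO).
3. The bicyclic ketone comes from a dienone made in the key annulation. Ring A is closed onto ring B by joining C4 and C1 through a two-carbon C2–C3 unit from vinyltriphenylphosphonium bromide: C3–C4 by radical addition, C1=C2 by intramolecular Wittig reaction. The ring B aldehyde is made from (R)-carvone in three steps.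
4. Enabling feature: in ring A, C4 is a gem-dimethyl carbon on the ring-fusion CH (C5), so it is the tertiary radical obtained by hydrogen-atom transfer to the isopropenyl group of carvone. C1 is a CH2 on the quaternary ring-fusion carbon C10, so its aldehyde form cannot enolise and acts only as an acceptor. C2 and C3 between them carry no substituent.
5. Ring order: ring B (from carvone), then ring A (key step), then the butenolide ring (last step).

Key step: step 4

Remark: atoms are given labdane numbers (decalin C1–C10, exocyclic methylene C17, C11 bearing OAc, butenolide C13–C16), and the target is read as the normal-series (5S,9S,10S,11R) isomer.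

## Route

Step 1
Reactants: 1 (R)-(−)-carvone
Product: 3 (5R)-6-methylcarvone as a mixture of C6 epimers, via carvone lithium dienolate 2 (not isolated)
Conditions: LiN(iPr)2, THF, −78 °C; MeI, −78 → 0 °C
Reagents that add atoms: iodomethane, CI
Why: Kinetic deprotonation at the α′ carbon gives the cross-conjugated lithium dienolate, whose C-methylation (enolate alkylation) is well established for carvone; the new stereocentre is erased again by the enolisation of step 2.

Step 2
Reactants: 3 (5R)-6-methylcarvone
Product: 5 (5S,6R)-6-(hydroxymethyl)-2,6-dimethyl-5-(prop-1-en-2-yl)cyclohex-2-en-1-one, via 6-methylcarvone lithium enolate 4 (not isolated)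
Conditions: LiN(iPr)2, THF, −78 °C; CH2O (gas, from cracked paraformaldehyde), −78 °C; H2O
Reagents that add atoms: formaldehyde, C=O
Why: Aldol hydroxymethylation of the fully substituted lithium enolate should take place anti to the neighbouring isopropenyl group, which sets the quaternary carbon (future C10) with CH2OH trans and CH3 cis to the isopropenyl group (the future trans ring fusion).

Step 3
Reactants: 5 hydroxymethyl ketone
Product: 6 (1R,6S)-1,3-dimethyl-2-oxo-6-(prop-1-en-2-yl)cyclohex-3-ene-1-carbaldehyde
Conditions: Dess–Martin periodinane, NaHCO3, CH2Cl2, 0 °C → rt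
Reagents that add atoms: none
Why: Dess–Martin oxidation of the neopentyl primary alcohol under buffered, non-basic conditions should give the non-enolisable aldehyde without retro-aldol loss of the one-carbon unit.

Step 4
Reactants: 6 keto aldehyde; 7 vinyltriphenylphosphonium bromide
Product: 10 (4aS,8aS)-2,5,5,8a-tetramethyl-4a,5,6,8a-tetrahydronaphthalen-1(4H)-one, via phosphonium bromide 8 (not isolated), via phosphorus ylide 9 (not isolated)
Conditions: Fe(acac)3 (30 mol %), PhSi(OiPr)H2, iPrOH, 7 (1.2 equiv), ClCH2CH2Cl, 0 °C → rt; solvent removed, residue rinsed with Et2O (8 not purified); then KOtBu, THF, 0 °C → rt (one flask)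
Reagents that add atoms: vinyltriphenylphosphonium bromide (7), C=C[P+](c1ccccc1)(c1ccccc1)c1ccccc1.[Br-]
Why: Proposed new method: a trivalent iron hydride formed from Fe(acac)3 and the silane transfers a hydrogen atom to the CH2 terminus of the isopropenyl group (which becomes one of the two C4 methyl groups), the tertiary C4 radical adds to the unsubstituted terminus of the vinylphosphonium cation to form C3–C4, and the α-phosphonio radical is reduced by divalent iron to the ylide 9 (radical-polar crossover), which is held as the salt 8 until KOtBu releases it and then closes ring A by intramolecular Wittig reaction with the C1 aldehyde to form C1=C2. The closest known reaction types are the iron-hydride Giese/aldol radical-polar crossover annulation of γ,δ-unsaturated aldehydes with enones (same radical, same aldehyde acceptor, same ring topology), the photoredox radical addition to vinylphosphonium salts with ylide formation and Wittig olefination, and the Schweizer annulation. Ring A closes in a 6-exo-trig sense (ylide carbon C2 onto the exocyclic C1=O, then loss of Ph3P=O from the oxaphosphetane), which can only give the cis ring alkene. No stereocentre is created: the trans ring fusion follows from the relative configuration set in step 2, in which the CHO group on C10 and the isopropenyl group on C5 are trans on ring B, so that C1 and C4 end up diequatorial. The step needs hydrogen-atom transfer to the electron-rich 1,1-disubstituted alkene in preference to the conjugated trisubstituted enone alkene, capture of the tertiary radical by the cationic acceptor faster than by the enone of a second molecule, and Wittig closure at the aldehyde and not at the C9 ketone; the last is secured by the higher electrophilicity of the aldehyde and by the strained bridgehead alkene that closure onto C9 would require.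

Step 5
Reactants: 10 dienone
Product: 11 (4aS,8aS)-2,5,5,8a-tetramethyloctahydronaphthalen-1(2H)-one as a mixture of C2 epimers
Conditions: H2 (1 atm), Pd/C, EtOAc, rt
Reagents that add atoms: none
Why: Heterogeneous hydrogenation should saturate both the cis-disubstituted C1=C2 alkene and the enone C7=C8 bond while leaving the hindered ketone, and the configuration created at C8 is irrelevant because C8 becomes trigonal again in step 6.

Step 6
Reactants: 11 saturated ketone
Product: 13 (4aS,8aS)-2,5,5,8a-tetramethyl-3,4,4a,5,6,7,8,8a-octahydronaphthalen-1-yl trifluoromethanesulfonate, via potassium enolate 12 (not isolated)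
Conditions: KN(SiMe3)2, THF, −78 → 0 °C; PhNTf2, −78 °C → rt; H2O
Reagents that add atoms: N-phenylbis(trifluoromethanesulfonimide), O=S(=O)(N(c1ccccc1)S(=O)(=O)C(F)(F)F)C(F)(F)F
Why: The ketone can enolise only toward C8 (C10 is quaternary), so deprotonation and O-triflation of the potassium enolate should give the tetrasubstituted C8=C9 enol triflate as a single regioisomer.

Step 7
Reactants: 13 enol triflate
Product: 14 methyl drim-8-en-11-oate, methyl (4aS,8aS)-2,5,5,8a-tetramethyl-3,4,4a,5,6,7,8,8a-octahydronaphthalene-1-carboxylate
Conditions: Pd(OAc)2, dppp, CO (1 atm), MeOH, Et3N, DMF, 70 °C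
Reagents that add atoms: carbon monoxide, [C-]#[O+]; methanol, CO
Why: Oxidative addition of zerovalent palladium to the vinyl triflate, CO insertion and methanolysis of the acylpalladium species (alkoxycarbonylation) introduce C11 as the methyl ester, a reaction type used on hindered cyclohexenyl triflates.

Step 8
Reactants: 14 methyl drim-8-en-11-oate
Product: 16 methyl albicanate, methyl (1S,4aS,8aS)-5,5,8a-trimethyl-2-methylidenedecahydronaphthalene-1-carboxylate, via exocyclic lithium dienolate 15 (not isolated)
Conditions: LiN(iPr)2, THF/DMPU, −78 °C; AcOH, −78 °C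
Reagents that add atoms: none
Why: Kinetic γ-deprotonation of the α,β-unsaturated ester takes a hydrogen from the methyl group syn to the ester (C17), and α-protonation of the exocyclic dienolate at C9 from the face opposite the axial C10 methyl group should give the β,γ-unsaturated ester with H-9 α and the ester equatorial (deconjugative protonation, as in the conversion of β- into γ-cyclogeranate).

Step 9
Reactants: 16 methyl albicanate
Product: 17 albicanol, [(1S,4aS,8aS)-5,5,8a-trimethyl-2-methylidenedecahydronaphthalen-1-yl]methanol
Conditions: LiAlH4, Et2O, 0 °C; H2O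
Reagents that add atoms: none
Why: Hydride reduction of the ester to the primary alcohol does not touch the 1,1-disubstituted alkene or the C9 stereocentre.

Step 10
Reactants: 17 albicanol
Product: 18 albicanal, (1S,4aS,8aS)-5,5,8a-trimethyl-2-methylidenedecahydronaphthalene-1-carbaldehyde
Conditions: Dess–Martin periodinane, NaHCO3, CH2Cl2, 0 °C
Reagents that add atoms: none
Why: Buffered Dess–Martin oxidation gives the β,γ-unsaturated aldehyde without base, which should avoid epimerisation at C9 and migration of the double bond into conjugation, and the aldehyde is used at once.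

Step 11
Reactants: 19 2-(bromomethyl)acrylic acid; 20 allyl alcohol
Product: 21 allyl 2-(bromomethyl)acrylate
Conditions: H2SO4 (cat.), benzene, reflux (Dean–Stark)
Reagents that add atoms: allyl alcohol (20), C=CCO
Why: Acid-catalysed Fischer esterification with azeotropic removal of water is the standard route to esters of 2-(bromomethyl)acrylic acid.

Step 12
Reactants: 18 albicanal; 21 allyl 2-(bromomethyl)acrylate
Product: 22 allyl 4-hydroxy-2-methylidene-4-[(1S,4aS,8aS)-5,5,8a-trimethyl-2-methylidenedecahydronaphthalen-1-yl]butanoate as a mixture of C11 epimers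
Conditions: Zn dust, THF/sat. aq NH4Cl, 0 °C → rt
Reagents that add atoms: allyl 2-(bromomethyl)acrylate (21), C=CCOC(=O)C(=C)CBr
Why: Zinc-mediated Barbier allylation in aqueous medium adds the 2-(alkoxycarbonyl)allyl unit through either of its equivalent CH2 termini to the aldehyde without base and forms C11–C12; the configuration at C11 is not relied on, because both epimers converge in step 13.

Step 13
Reactants: 22 hydroxy ester
Product: 23 allyl 2-methylidene-4-oxo-4-[(1S,4aS,8aS)-5,5,8a-trimethyl-2-methylidenedecahydronaphthalen-1-yl]butanoate
Conditions: Dess–Martin periodinane, NaHCO3, CH2Cl2, 0 °C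
Reagents that add atoms: none
Why: Buffered Dess–Martin oxidation converts both C11 epimers into one ketone under conditions mild enough to keep the two exocyclic alkenes that flank the carbonyl group out of conjugation.

Step 14
Reactants: 23 keto ester
Product: 24 allyl (4R)-4-hydroxy-2-methylidene-4-[(1S,4aS,8aS)-5,5,8a-trimethyl-2-methylidenedecahydronaphthalen-1-yl]butanoate
Conditions: (S)-2-methyl-CBS-oxazaborolidine, catecholborane, toluene, −78 → −40 °C; H2O
Reagents that add atoms: none
Why: Corey–Bakshi–Shibata reduction treats the ring carbon C9 as the large and the C12 methylene as the small substituent of the C11 ketone, which for the (S)-catalyst should give the 11R alcohol under reagent control, while the low temperature and the non-basic medium should keep both exocyclic alkenes in place.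

Step 15
Reactants: 24 (11R)-hydroxy ester
Product: 25 allyl (4R)-4-acetoxy-2-methylidene-4-[(1S,4aS,8aS)-5,5,8a-trimethyl-2-methylidenedecahydronaphthalen-1-yl]butanoate
Conditions: Ac2O, DMAP, Et3N, CH2Cl2, 0 °C → rt
Reagents that add atoms: acetic anhydride, CC(=O)OC(C)=O
Why: DMAP-catalysed acetylation of the hindered secondary alcohol installs the C11 acetate without touching the stereocentre.

Step 16
Reactants: 25 acetoxy diene ester
Product: 26 CNP0182424.2, (1R)-2-(2-oxo-2,5-dihydrofuran-3-yl)-1-[(1S,4aS,8aS)-5,5,8a-trimethyl-2-methylidenedecahydronaphthalen-1-yl]ethyl acetate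
Conditions: second-generation Grubbs catalyst (10 mol %), toluene, 80 °C, high dilution
Reagents that add atoms: none
Why: Ring-closing metathesis between the allyl ester alkene and the 1,1-disubstituted acrylate alkene closes the five-membered butenolide (C13=C14) with loss of ethylene, a known route to α-substituted butenolides, while the hindered C8=C17 alkene should stay out because its only small-ring closure would need a tetrasubstituted alkene.

## Compound list

1 | (R)-(−)-carvone | CC1=CC[C@H](CC1=O)C(C)=C | starting material
2 | carvone lithium dienolate | CC1=CC[C@@H](C(C)=C)C=C1O[Li] | intermediate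
3 | (5R)-2,6-dimethyl-5-(prop-1-en-2-yl)cyclohex-2-en-1-one (6-methylcarvone, C6 epimers) | CC1=CC[C@@H](C(C)=C)C(C)C1=O | intermediate
4 | 6-methylcarvone lithium enolate | CC1=CC[C@@H](C(C)=C)C(C)=C1O[Li] | intermediate
5 | (5S,6R)-6-(hydroxymethyl)-2,6-dimethyl-5-(prop-1-en-2-yl)cyclohex-2-en-1-one (CH2OH trans to isopropenyl) | CC1=CC[C@@H](C(C)=C)[C@](C)(CO)C1=O | intermediate
6 | (1R,6S)-1,3-dimethyl-2-oxo-6-(prop-1-en-2-yl)cyclohex-3-ene-1-carbaldehyde | CC1=CC[C@@H](C(C)=C)[C@](C)(C=O)C1=O | intermediate
7 | vinyltriphenylphosphonium bromide | C=C[P+](c1ccccc1)(c1ccccc1)c1ccccc1.[Br-] | starting material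
8 | {3-[(1S,2R)-2-formyl-2,4-dimethyl-3-oxocyclohex-4-en-1-yl]-3-methylbutyl}triphenylphosphonium bromide | CC1=CC[C@@H](C(C)(C)CC[P+](c2ccccc2)(c2ccccc2)c2ccccc2)[C@](C)(C=O)C1=O.[Br-] | intermediate
9 | ylide of 8, {3-[(1S,2R)-2-formyl-2,4-dimethyl-3-oxocyclohex-4-en-1-yl]-3-methylbutylidene}triphenylphosphorane | CC1=CC[C@@H](C(C)(C)CC=P(c2ccccc2)(c2ccccc2)c2ccccc2)[C@](C)(C=O)C1=O | intermediate
10 | (4aS,8aS)-2,5,5,8a-tetramethyl-4a,5,6,8a-tetrahydronaphthalen-1(4H)-one | CC1=CC[C@H]2C(C)(C)CC=C[C@]2(C)C1=O | intermediate
11 | (4aS,8aS)-2,5,5,8a-tetramethyloctahydronaphthalen-1(2H)-one (C2 epimers) | CC1CC[C@H]2C(C)(C)CCC[C@]2(C)C1=O | intermediate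
12 | potassium enolate of 11 | CC1=C(O[K])[C@@]2(C)CCCC(C)(C)[C@@H]2CC1 | intermediate
13 | (4aS,8aS)-2,5,5,8a-tetramethyl-3,4,4a,5,6,7,8,8a-octahydronaphthalen-1-yl trifluoromethanesulfonate | CC1=C(OS(=O)(=O)C(F)(F)F)[C@@]2(C)CCCC(C)(C)[C@@H]2CC1 | intermediate
14 | methyl drim-8-en-11-oate | CC1=C(C(=O)OC)[C@@]2(C)CCCC(C)(C)[C@@H]2CC1 | intermediate
15 | exocyclic lithium dienolate of 14 | C=C1CC[C@H]2C(C)(C)CCC[C@]2(C)C1=C(OC)O[Li] | intermediate
16 | methyl albicanate, methyl (1S,4aS,8aS)-5,5,8a-trimethyl-2-methylidenedecahydronaphthalene-1-carboxylate | C=C1CC[C@H]2C(C)(C)CCC[C@]2(C)[C@H]1C(=O)OC | intermediate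
17 | albicanol, [(1S,4aS,8aS)-5,5,8a-trimethyl-2-methylidenedecahydronaphthalen-1-yl]methanol | C=C1CC[C@H]2C(C)(C)CCC[C@]2(C)[C@H]1CO | intermediate
18 | albicanal, (1S,4aS,8aS)-5,5,8a-trimethyl-2-methylidenedecahydronaphthalene-1-carbaldehyde | C=C1CC[C@H]2C(C)(C)CCC[C@]2(C)[C@H]1C=O | intermediate
19 | 2-(bromomethyl)acrylic acid | OC(=O)C(=C)CBr | starting material
20 | allyl alcohol | C=CCO | starting material
21 | allyl 2-(bromomethyl)acrylate | C=CCOC(=O)C(=C)CBr | intermediate
22 | allyl 4-hydroxy-2-methylidene-4-[(1S,4aS,8aS)-5,5,8a-trimethyl-2-methylidenedecahydronaphthalen-1-yl]butanoate (C11 epimers) | C=C1CC[C@H]2C(C)(C)CCC[C@]2(C)[C@H]1C(O)CC(=C)C(=O)OCC=C | intermediate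
23 | allyl 2-methylidene-4-oxo-4-[(1S,4aS,8aS)-5,5,8a-trimethyl-2-methylidenedecahydronaphthalen-1-yl]butanoate | C=C1CC[C@H]2C(C)(C)CCC[C@]2(C)[C@H]1C(=O)CC(=C)C(=O)OCC=C | intermediate
24 | allyl (4R)-4-hydroxy-2-methylidene-4-[(1S,4aS,8aS)-5,5,8a-trimethyl-2-methylidenedecahydronaphthalen-1-yl]butanoate | C=C1CC[C@H]2C(C)(C)CCC[C@]2(C)[C@H]1[C@@H](CC(=C)C(=O)OCC=C)O | intermediate
25 | allyl (4R)-4-acetoxy-2-methylidene-4-[(1S,4aS,8aS)-5,5,8a-trimethyl-2-methylidenedecahydronaphthalen-1-yl]butanoate | C=C1CC[C@H]2C(C)(C)CCC[C@]2(C)[C@H]1[C@@H](CC(=C)C(=O)OCC=C)OC(C)=O | intermediate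
26 | CNP0182424.2, (11R)-11-acetoxylabda-8(17),13-dien-16,15-olide | C=C1CC[C@H]2C(C)(C)CCC[C@]2(C)[C@H]1[C@@H](CC1=CCOC1=O)OC(C)=O | target

## Step count and risks

Total step count: 16. Longest linear sequence: 15 steps (steps 1–10 and 12–16); step 11 is a one-step side branch.

Steps most likely to fail:

1. Step 4 (proposed new method). The iron-hydride cycle may stall if the α-phosphonio radical is not reduced and the iron is not returned to its trivalent state. The aldehyde may be hydrosilylated. On base addition, deformylation of the β-keto aldehyde (retro-Claisen) may compete with ylide formation. Fallback with known chemistry, setting out from 6: the established iron-hydride Giese/aldol annulation is run with acrolein as the two-carbon acceptor (Fe(acac)3, PhSi(OiPr)H2, iPrOH/ClCH2CH2Cl). The tertiary radical adds to acrolein and the resulting enolate closes onto the C1 aldehyde, which should give the ring A hydroxy aldehyde F1. Acid-catalysed dehydration (TsOH, toluene) should give the ring A enal F2. Decarbonylation with stoichiometric RhCl(PPh3)3 (toluene, reflux) removes the formyl group and comes back to the route at 10.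

2. Step 8. Regiocontrol of the γ-deprotonation may be lost (ring CH2 at C7 instead of the syn methyl group), or the dienolate may be reprotonated at the γ carbon, which returns 14 or gives the endocyclic isomer. Fallback, setting out from 14: photochemical deconjugation (254 nm, catalytic weak base, Et2O/MeOH). Photoenolisation by 1,5-hydrogen shift can take the hydrogen only from the methyl group syn to the ester, and ketonisation of the dienol at C9 should lead directly to 16, where the route is rejoined; no strong base and no new intermediate are involved.

3. Step 14. The double bonds of keto ester 23 may migrate into conjugation before or during the reduction, or facial control at the hindered C11 ketone may be insufficient. Fallback, setting out from 22: the C11 epimers are separated by chromatography. The 11R epimer is identical with 24 and goes on as in step 15. The 11S epimer, allyl (4S)-4-hydroxy-2-methylidene-4-[(1S,4aS,8aS)-5,5,8a-trimethyl-2-methylidenedecahydronaphthalen-1-yl]butanoate F3, is converted by Mitsunobu esterification with acetic acid (PPh3, DIAD, inversion at C11) directly into 25, where the route is rejoined, so that ketone 23 is never made.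

Further compounds
F1 | step 4 | ring A hydroxy aldehyde: 2-formyl-1-hydroxy derivative of 10 with C1–C2 saturated (labdane numbering, C1 and C2 epimers) | CC1=CC[C@H]2C(C)(C)CC(C=O)C(O)[C@]2(C)C1=O
F2 | step 4 | ring A enal: 2-formyl derivative of 10 (CHO on C2 of the C1=C2 bond) | CC1=CC[C@H]2C(C)(C)CC(C=O)=C[C@]2(C)C1=O
F0 | step 8 | none | none
F3 | step 14 | allyl (4S)-4-hydroxy-2-methylidene-4-[(1S,4aS,8aS)-5,5,8a-trimethyl-2-methylidenedecahydronaphthalen-1-yl]butanoate | C=C1CC[C@H]2C(C)(C)CCC[C@]2(C)[C@H]1[C@H](CC(=C)C(=O)OCC=C)O
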